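**Assumption:** the target is taken exactly as drawn, i.e. OMe at C8 of the fused ring (peri to C1) and (1S,2S), which places the 1-aryl and 2-aroyl groups cis; both methoxy-dihydroxybenzaldehydes are taken as catalogue chemicals.

**Retrosynthetic overview**
- The only ring made is the dihydronaphthalene. It is closed last, as in the biogenesis of α,α'-linked (8-8') retrochalcone dimers: an arene (ring A) attacks a quinone-methide-type benzylic cation (C1–C8a), then the enol becomes the C2 ketone. A chiral Brønsted acid sets C1 and C2 in that one step.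
- Two licochalcone B halves would close para to the 3-OH and give the 5-OMe isomer. The drawn 8-OMe ring needs a 3,4-dioxygenated 5-methoxyphenyl half, so the precursor is an unsymmetrical 2,3-bis(arylidene)-1,4-diketone, the aromatised tautomer of the 8-8' bis-quinone methide.
- The 8-8' bond (C2–C3) is made first as a symmetrical 1,4-diketone by oxidative enolate dimerisation. The two different arylidene arms are then added by two aldol condensations.
- Triisopropylsilyl ethers carry all phenols, block the wrong ortho position of ring A during ring closure, and are removed last with buffered HF·pyridine.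

**Route**

Step 1
Reactants: 1 4'-hydroxyacetophenone
Product: 2 1-[4-(triisopropylsilyloxy)phenyl]ethanone
Conditions: iPr3SiCl (1.2 equiv), imidazole (2.5 equiv), DMF, rt
Reagents that add atoms: triisopropylsilyl chloride, CC(C)[Si](Cl)(C(C)C)C(C)C
Why: Imidazole-promoted O-silylation of a phenol; the aryl triisopropylsilyl ether survives the amide base, the amine condensations and the acid step that follow.

Step 2
Reactants: 2 1-[4-(triisopropylsilyloxy)phenyl]ethanone (two molecules)
Product: 4 1,4-bis[4-(triisopropylsilyloxy)phenyl]butane-1,4-dione, via lithium enolate 3 (not isolated)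
Conditions: LiN(iPr)2 (1.05 equiv), THF, −78 °C; then CuCl2 (1.1 equiv), DMF, −78 °C → rt
Reagents that add atoms: none
Why: Oxidative homocoupling of a ketone lithium enolate with CuCl2 (Saegusa-type enolate dimerisation) forges the C2–C3 (8-8') bond as a symmetrical 1,4-diketone, so no cross-coupling selectivity is needed.

Step 3
Reactants: 5 3,4-dihydroxy-5-methoxybenzaldehyde
Product: 6 3-methoxy-4,5-bis(triisopropylsilyloxy)benzaldehyde
Conditions: iPr3SiCl (2.6 equiv), imidazole (5 equiv), 4-(dimethylamino)pyridine (0.1 equiv), DMF, 50 °C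
Reagents that add atoms: triisopropylsilyl chloride, CC(C)[Si](Cl)(C(C)C)C(C)C
Why: Exhaustive O-silylation of the catechol; the two neighbouring silyloxy groups are the steric control element for the later ring closure.

Step 4
Reactants: 4 1,4-bis[4-(triisopropylsilyloxy)phenyl]butane-1,4-dione (2.5 equiv, excess recovered); 6 3-methoxy-4,5-bis(triisopropylsilyloxy)benzaldehyde
Product: 7 (E)-2-[3-methoxy-4,5-bis(triisopropylsilyloxy)benzylidene]-1,4-bis[4-(triisopropylsilyloxy)phenyl]butane-1,4-dione
Conditions: piperidine (0.3 equiv), acetic acid (0.3 equiv), toluene, 90 °C, 4 Å molecular sieves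
Reagents that add atoms: none
Why: Amine/acid-catalysed crossed aldol condensation (Knoevenagel type) of one methylene of the diketone with a non-enolisable aldehyde, with loss of one water; the excess of 4 keeps it to one arm, and the E alkene (aryl trans to aroyl) is the thermodynamic one.

Step 5
Reactants: 8 3,4-dihydroxy-2-methoxybenzaldehyde
Product: 9 2-methoxy-3,4-bis(triisopropylsilyloxy)benzaldehyde
Conditions: iPr3SiCl (2.6 equiv), imidazole (5 equiv), 4-(dimethylamino)pyridine (0.1 equiv), DMF, 50 °C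
Reagents that add atoms: triisopropylsilyl chloride, CC(C)[Si](Cl)(C(C)C)C(C)C
Why: Same O-silylation as in step 3; it removes the acidic phenols that would deactivate the aldehyde in the next condensation.

Step 6
Reactants: 7 (E)-2-[3-methoxy-4,5-bis(triisopropylsilyloxy)benzylidene]-1,4-bis[4-(triisopropylsilyloxy)phenyl]butane-1,4-dione; 9 2-methoxy-3,4-bis(triisopropylsilyloxy)benzaldehyde (1.5 equiv)
Product: 10 (2E,3E)-2-[2-methoxy-3,4-bis(triisopropylsilyloxy)benzylidene]-3-[3-methoxy-4,5-bis(triisopropylsilyloxy)benzylidene]-1,4-bis[4-(triisopropylsilyloxy)phenyl]butane-1,4-dione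
Conditions: piperidine (0.3 equiv), acetic acid (0.3 equiv), toluene, 90 °C, 4 Å molecular sieves
Reagents that add atoms: none
Why: Second aldol condensation (Knoevenagel type), again with loss of one water, at the remaining methylene of 7, which is alpha to its ketone and allylic to the enone; E geometry again puts each aryl trans to its aroyl, and so places ring A cis to C2 as the ring closure requires.

Step 7
Reactants: 10 (2E,3E)-2-[2-methoxy-3,4-bis(triisopropylsilyloxy)benzylidene]-3-[3-methoxy-4,5-bis(triisopropylsilyloxy)benzylidene]-1,4-bis[4-(triisopropylsilyloxy)phenyl]butane-1,4-dione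
Product: 12 (1S,2S)-hexakis-O-(triisopropylsilyl) derivative of the target, via cyclised enol 11 (not isolated)
Conditions: 3,3'-bis(2,4,6-triisopropylphenyl)-1,1'-binaphthalene-2,2'-diyl N-(trifluoromethanesulfonyl)phosphoramidate (10 mol%, the enantiomer that gives (1S,2S)-12), toluene, −40 °C, 4 Å molecular sieves; cold quench with solid NaHCO3
Reagents that add atoms: none
Why: Proposed new method: the chiral acid protonates the aroyl carbonyl on C2 and gives an ion-paired para-silyloxybenzyl cation (an O-silylated quinone methide) at C1; this arm ionises rather than the other because its cation is stabilised by both the para-OSi and the ortho-OMe group of ring B, whereas the ring A arylidene has only a para-OSi donor. Ring A attacks the cation through its carbon ortho to OMe and para to a silyloxy group, because closure at the other ortho carbon would force a buttressed OSi(iPr)3 into the peri position, and this puts OMe at C8; the single free ortho carbon of ring B is para only to a twisted, flanked silyloxy group and is the poorer nucleophile. The chiral counter-anion selects the C1 face; the handedness of the acid is chosen to give 1S in 12. The resulting enol 11 is protonated at C2 anti to the pseudoaxial C1 aryl group, which gives the 1,2-cis (1S,2S) ketone under kinetic control at low temperature. Closest known reactions: the Brønsted-acid cyclisation of bis(benzylidene)succinates to 1-aryl-1,2-dihydronaphthalenes (intramolecular Friedel–Crafts), the chiral N-triflylphosphoramide-catalysed Nazarov cyclisation with kinetic enol protonation to cis products, and chiral phosphoric acid Friedel–Crafts additions to para-quinone methides.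

Step 8
Reactants: 12 (1S,2S)-hexakis-O-(triisopropylsilyl) derivative of the target
Product: 13 target
Conditions: HF·pyridine (excess), pyridine, THF, 0 °C → rt, under argon
Reagents that add atoms: none
Why: Fluoride cleavage of the six aryl silyl ethers in a pyridine-buffered medium; neither a strong base nor a strong acid is present, so the epimerisable C2–H (the less stable cis isomer) and the free catechols are not touched, and C1 is not involved.

**Compound list**
1 | 4'-hydroxyacetophenone | CC(=O)c1ccc(O)cc1 | starting material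
2 | 1-[4-(triisopropylsilyloxy)phenyl]ethanone | CC(=O)c1ccc(O[Si](C(C)C)(C(C)C)C(C)C)cc1 | intermediate
3 | lithium 1-[4-(triisopropylsilyloxy)phenyl]ethenolate (not isolated) | [Li]OC(=C)c1ccc(O[Si](C(C)C)(C(C)C)C(C)C)cc1 | intermediate
4 | 1,4-bis[4-(triisopropylsilyloxy)phenyl]butane-1,4-dione | O=C(CCC(=O)c1ccc(O[Si](C(C)C)(C(C)C)C(C)C)cc1)c1ccc(O[Si](C(C)C)(C(C)C)C(C)C)cc1 | intermediate
5 | 3,4-dihydroxy-5-methoxybenzaldehyde (5-hydroxyvanillin) | COc1cc(C=O)cc(O)c1O | starting material
6 | 3-methoxy-4,5-bis(triisopropylsilyloxy)benzaldehyde | COc1cc(C=O)cc(O[Si](C(C)C)(C(C)C)C(C)C)c1O[Si](C(C)C)(C(C)C)C(C)C | intermediate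
7 | (E)-2-[3-methoxy-4,5-bis(triisopropylsilyloxy)benzylidene]-1,4-bis[4-(triisopropylsilyloxy)phenyl]butane-1,4-dione | O=C(c1ccc(O[Si](C(C)C)(C(C)C)C(C)C)cc1)/C(CC(=O)c1ccc(O[Si](C(C)C)(C(C)C)C(C)C)cc1)=C/c1cc(OC)c(O[Si](C(C)C)(C(C)C)C(C)C)c(O[Si](C(C)C)(C(C)C)C(C)C)c1 | intermediate
8 | 3,4-dihydroxy-2-methoxybenzaldehyde | COc1c(C=O)ccc(O)c1O | starting material
9 | 2-methoxy-3,4-bis(triisopropylsilyloxy)benzaldehyde | COc1c(C=O)ccc(O[Si](C(C)C)(C(C)C)C(C)C)c1O[Si](C(C)C)(C(C)C)C(C)C | intermediate
10 | (2E,3E)-2-[2-methoxy-3,4-bis(triisopropylsilyloxy)benzylidene]-3-[3-methoxy-4,5-bis(triisopropylsilyloxy)benzylidene]-1,4-bis[4-(triisopropylsilyloxy)phenyl]butane-1,4-dione | O=C(c1ccc(O[Si](C(C)C)(C(C)C)C(C)C)cc1)/C(=C/c1ccc(O[Si](C(C)C)(C(C)C)C(C)C)c(O[Si](C(C)C)(C(C)C)C(C)C)c1OC)C(=C\c1cc(OC)c(O[Si](C(C)C)(C(C)C)C(C)C)c(O[Si](C(C)C)(C(C)C)C(C)C)c1)/C(=O)c1ccc(O[Si](C(C)C)(C(C)C)C(C)C)cc1 | intermediate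
11 | cyclised enol (not isolated): 1-aryl-1H-naphthalene carrying the 3-aroyl group and a 2-[hydroxy(aryl)methylidene] group, C1 configured as in 12, enol geometry not defined | COc1c([C@H]2c3c(cc(O[Si](C(C)C)(C(C)C)C(C)C)c(O[Si](C(C)C)(C(C)C)C(C)C)c3OC)C=C(C(=O)c3ccc(O[Si](C(C)C)(C(C)C)C(C)C)cc3)C2=C(O)c2ccc(O[Si](C(C)C)(C(C)C)C(C)C)cc2)ccc(O[Si](C(C)C)(C(C)C)C(C)C)c1O[Si](C(C)C)(C(C)C)C(C)C | intermediate
12 | [(1S,2S)-8-methoxy-1-[2-methoxy-3,4-bis(triisopropylsilyloxy)phenyl]-6,7-bis(triisopropylsilyloxy)-1,2-dihydronaphthalene-2,3-diyl]bis{[4-(triisopropylsilyloxy)phenyl]methanone}, 1-aryl and 2-aroyl cis | COc1c([C@H]2c3c(cc(O[Si](C(C)C)(C(C)C)C(C)C)c(O[Si](C(C)C)(C(C)C)C(C)C)c3OC)C=C(C(=O)c3ccc(O[Si](C(C)C)(C(C)C)C(C)C)cc3)[C@H]2C(=O)c2ccc(O[Si](C(C)C)(C(C)C)C(C)C)cc2)ccc(O[Si](C(C)C)(C(C)C)C(C)C)c1O[Si](C(C)C)(C(C)C)C(C)C | intermediate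
13 | [(1S,2S)-1-(3,4-dihydroxy-2-methoxyphenyl)-6,7-dihydroxy-8-methoxy-1,2-dihydronaphthalene-2,3-diyl]bis[(4-hydroxyphenyl)methanone] | COc1c([C@H]2c3c(cc(O)c(O)c3OC)C=C(C(=O)c3ccc(O)cc3)[C@H]2C(=O)c2ccc(O)cc2)ccc(O)c1O | target

**Step count**
Total steps: 8. Longest linear sequence: 6 (steps 1, 2, 4, 6, 7, 8).

**Steps most likely to fail**

Step 7 (ring closure). Four things must go right at once: which ortho carbon of ring A closes, the C1 face, kinetic cis protonation at C2, and no O-cyclisation of the diketone to a furan. Fallback, from 10 back to 12: give up catalyst control and cyclise 10 with achiral (CF3SO2)2NH (5 mol%, CH2Cl2, −60 °C) to the racemic cis-dihydronaphthalene. This is a 1:1 mixture of 12 and its mirror image, the (1R,2R)-hexakis(triisopropylsilyl) ether F1. The two are separated by preparative chromatography on an amylose tris(3,5-dimethylphenylcarbamate) phase, and the (1S,2S) fraction is 12.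

Step 4 (first condensation). The methylene of 7 is more acidic than those of 4, so the symmetrical bis-arylidene can form, and arylidene 1,4-diketones can drift to furans. Fallback, from 4 back to 7: dehydrogenate 4 with 2-iodoxybenzoic acid (DMSO/toluene, 80 °C) to the ene-dione (E)-1,4-bis[4-(triisopropylsilyloxy)phenyl]but-2-ene-1,4-dione F2. Addition of PPh3 (toluene, rt; conjugate addition and proton shift) gives the stabilised ylide 1,4-bis[4-(triisopropylsilyloxy)phenyl]-2-(triphenylphosphoranylidene)butane-1,4-dione F3. Its Wittig reaction with 6 (toluene, 80 °C) can only install one arm and gives 7 as the E isomer.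

Step 6 (second condensation). The aldehyde 9 is hindered by its ortho OMe group, and the dienolate of 7 may isomerise instead of condensing. Fallback, from 7 back to 10: deprotonate 7 with LiN(SiMe3)2 (THF, −78 °C) and add 9 to obtain the aldol 2-{hydroxy[2-methoxy-3,4-bis(triisopropylsilyloxy)phenyl]methyl}-3-[(E)-3-methoxy-4,5-bis(triisopropylsilyloxy)benzylidene]-1,4-bis[4-(triisopropylsilyloxy)phenyl]butane-1,4-dione F4 as a diastereomer mixture. Dehydration with methyl N-(triethylammoniosulfonyl)carbamate (toluene, 50 °C) gives 10.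

**Further compounds**
F1 | step 7 | [(1R,2R)-8-methoxy-1-[2-methoxy-3,4-bis(triisopropylsilyloxy)phenyl]-6,7-bis(triisopropylsilyloxy)-1,2-dihydronaphthalene-2,3-diyl]bis{[4-(triisopropylsilyloxy)phenyl]methanone} (enantiomer of 12) | COc1c([C@@H]2c3c(cc(O[Si](C(C)C)(C(C)C)C(C)C)c(O[Si](C(C)C)(C(C)C)C(C)C)c3OC)C=C(C(=O)c3ccc(O[Si](C(C)C)(C(C)C)C(C)C)cc3)[C@@H]2C(=O)c2ccc(O[Si](C(C)C)(C(C)C)C(C)C)cc2)ccc(O[Si](C(C)C)(C(C)C)C(C)C)c1O[Si](C(C)C)(C(C)C)C(C)C
F2 | step 4 | (E)-1,4-bis[4-(triisopropylsilyloxy)phenyl]but-2-ene-1,4-dione | O=C(/C=C/C(=O)c1ccc(O[Si](C(C)C)(C(C)C)C(C)C)cc1)c1ccc(O[Si](C(C)C)(C(C)C)C(C)C)cc1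
F3 | step 4 | 1,4-bis[4-(triisopropylsilyloxy)phenyl]-2-(triphenylphosphoranylidene)butane-1,4-dione | O=C(CC(=P(c1ccccc1)(c1ccccc1)c1ccccc1)C(=O)c1ccc(O[Si](C(C)C)(C(C)C)C(C)C)cc1)c1ccc(O[Si](C(C)C)(C(C)C)C(C)C)cc1
F4 | step 6 | 2-{hydroxy[2-methoxy-3,4-bis(triisopropylsilyloxy)phenyl]methyl}-3-[(E)-3-methoxy-4,5-bis(triisopropylsilyloxy)benzylidene]-1,4-bis[4-(triisopropylsilyloxy)phenyl]butane-1,4-dione (diastereomer mixture) | O=C(c1ccc(O[Si](C(C)C)(C(C)C)C(C)C)cc1)C(C(O)c1ccc(O[Si](C(C)C)(C(C)C)C(C)C)c(O[Si](C(C)C)(C(C)C)C(C)C)c1OC)/C(=C\c1cc(OC)c(O[Si](C(C)C)(C(C)C)C(C)C)c(O[Si](C(C)C)(C(C)C)C(C)C)c1)C(=O)c1ccc(O[Si](C(C)C)(C(C)C)C(C)C)cc1
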